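**Slow start.** Q appears slowly: at 3.00 h the gamma run holds 6.8% of its Z as Q, which taken one to one would take up 7.16% of its L, not counting any L held in other forms. As a first reckoning, assumed and not shown, [L] and the Z charged are frozen at their charged values.

| flask | Z | L | remark | time |
|---|---|---|---|---|
| gamma | 0.83 M (in portions, 3) | 0.788 M | run made earlier; portions every 1.5 h |  |
| Sunday's | 0.75 M (in portions, 3) | 0.788 M | the portions of Z follow each other after 1.5 h, the first at the start | 5.0 h |
| Saturday's | 1.2 M | 0.250 M | everything together at the start | 5.0 h |

gamma run (percent of the Z charged)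

| time / h | Q / % |
|---|---|
| 0.250 | 0.4 |
| 0.833 | 0.1 |
| 1.33 | 1.8 |
| 2.00 | 3.7 |
| 3.00 | 6.8 |

(standard deviation of a reading: 0.3 percentage points)

- a reading or a percentage of Q counts all its forms, free or not

- the flask that ends with the higher amount of Q, in percent of the Z charged, or "neither" when 2 percentage points or less lies between them (Sunday's / Saturday's / neither)
- final Q, as a percentage of the Z charged, in Sunday's
- final Q, as a percentage of the Z charged, in Saturday's

**Exposure rule.** With both frozen, the percentage of Q grows in proportion to the exposure: [L] multiplied by the mean time the charged Z has spent in the flask. For these evenly spaced portions, that mean time is the elapsed time less one interval. The gamma run at 3.00 h has an exposure of 70.9 M·min, so its reading gives 9.59 × 10⁻⁴ M⁻¹ min⁻¹, the yield per exposure, with the scatter of 0.3 percentage points in it. Sunday's has an exposure of 165 M·min, which gives 15.9%. Saturday's has 75.0 M·min, which gives 7.19%, below the 20.8% allowed by L, its limiting reagent. Taken one to one, Saturday's figure would take up 34.5% of its L and Sunday's 15.1%, so freezing [L] makes both figures lean high, and it is coarser for Saturday's.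

**Turned round.** Saturday's keeps its Z longer, 5.0 h against 3.50 h, but at lower [L]. Sunday's still has twice the exposure of Saturday's. Within this reckoning, for Saturday's to lead, yield would have to follow [L] to a power below 0.311, and the gamma run, with one [L], does not test that power. This reckoning takes the first power and answers Sunday's.

**The flask.** The forecast also names Sunday's, lower on both figures at 13.1% against 5.7%, and notes that “the order in L is untested because only one L was used”. The flask gives Sunday's, with 15.1% against 5.21%.

    Z + L ⇌ D (K = 0.780 M⁻¹, k = 0.0120 M⁻¹ min⁻¹)
    Q ⇌ J (K = 1.00, k = 0.0170 min⁻¹)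
    L + Q ⇌ X, settled at all times (K = 26.0 M⁻¹)
    D ⇌ Q + G (K = 1.50 M, k = 0.00380 min⁻¹)

**Early binding.** Per exposure, Sunday's made 9.15 × 10⁻⁴ M⁻¹ min⁻¹ against the 9.59 × 10⁻⁴ M⁻¹ min⁻¹ read earlier, and Saturday's made 6.94 × 10⁻⁴ M⁻¹ min⁻¹. Saturday's neighbour with 1.0 M of L has an exposure of 300 M·min and ends at 20.7%, or 6.91 × 10⁻⁴ M⁻¹ min⁻¹ per exposure. In Saturday's, half of the turnover of Z + L into D is done by 0.478 h, whereas half of the turnover of D into Q + G takes until 2.38 h. At 5.00 h, unbound L in Saturday's stands at 29.5% of its own charge.

The data stem from a simulated flask from invented constants; scatter was added.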